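**Plan**

Retrosynthesis: the diene is cut at C14=C15 and C12=C13 (two Wittig olefinations) and C11–C12 by one-carbon homologation of a formyl group on C9. Ring B is then cut at C8–C9 (enamine/copper Conia-ene closure of a C11 aldehyde onto a C8≡C17 alkyne), and the two arms are cut from ring A at C9–C10 (enolate allylation) and C5–C6 (conjugate addition).
Forward order: ring A is a purchased 4-oxocyclohexane-1,1-diester that is made into the 2-methyl enone. One operation adds the C6–C7–C8–C17 arm to C5 and the C9–C11 arm to C10, ring B is closed, and the side chain is grown outward from C11.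
Enabling feature: the exocyclic C8=C17 methylene is attached to C9, and C9 carries C11. With C11 as an aldehyde, C9 is an enamine carbon that can add to the internal carbon of a terminal alkyne held on C5, which closes six-membered ring B (C5–C6–C7–C8–C9–C10) and leaves C17 as the methylene.
Stereochemistry: C5 comes from a chiral copper catalyst, C10 from allylation anti to the C5 chain, C9 from the chair-like ring closure, and C1 from axial hydride delivery. C4 comes from selective reduction of the equatorial ester of the gem-diester (C4 carries two equal esters until then), and the 12E alkene from a stabilised ylide.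

Key step: step 7

Remark: atom numbers C1–C20 are those of the labdane skeleton of the target (1S,4R,5S,9R,10S); systematic names of the bicyclic compounds use naphthalene locants (1 = C4, 4 = C1, 4a = C10, 5 = C9, 8a = C5).
Remark: descriptors that change between neighbouring compounds (ring position 3 in 11 and 12, 4a in 19 and 20) reflect a change of CIP priorities only; no centre is inverted anywhere in the route.
Remark: 4-bromobut-1-yne is used as its commercial C-silylated form 5, because a free alkyne C–H would quench the Grignard reagent.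
Remark: the ligand enantiomer in step 4 is chosen to give the 5S product; the sense is checked on the first run.

**Route**

Step 1
Reactants: 1 dimethyl 4-oxocyclohexane-1,1-dicarboxylate
Product: 2 dimethyl 4-oxocyclohex-2-ene-1,1-dicarboxylate
Conditions: Pd(O2CCF3)2 (5 mol %), DMSO (10 mol %), O2 (1 atm), AcOH, 80 °C
Reagents that add atoms: none
Why: Palladium-catalysed aerobic α,β-dehydrogenation of a cyclohexanone (palladium enolate, then β-hydride elimination) should stop at the enone, because 1 is symmetrical so only one enone exists and the quaternary C4 blocks aromatisation.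

Step 2
Reactants: 2 dimethyl 4-oxocyclohex-2-ene-1,1-dicarboxylate
Product: 3 dimethyl 3-iodo-4-oxocyclohex-2-ene-1,1-dicarboxylate
Conditions: I2 (2 equiv), pyridine/CH2Cl2 (1:1), 0 °C to rt
Reagents that add atoms: iodine, II
Why: Pyridine-mediated α-iodination of an enone (conjugate addition of pyridine, iodination of the enolate, elimination) places iodine only on the α-carbon, the future C10, as it does for other 4,4-disubstituted cyclohexenones.

Step 3
Reactants: 3 dimethyl 3-iodo-4-oxocyclohex-2-ene-1,1-dicarboxylate
Product: 4 dimethyl 3-methyl-4-oxocyclohex-2-ene-1,1-dicarboxylate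
Conditions: Me4Sn (1.5 equiv), Pd2(dba)3 (2.5 mol %), AsPh3 (10 mol %), CuI (10 mol %), NMP, 70 °C
Reagents that add atoms: tetramethylstannane, C[Sn](C)(C)C
Why: Stille coupling of an α-iodoenone with tetramethylstannane is a standard route to α-methyl enones, the copper co-catalyst speeding transmetalation of the methyl group.

Step 4
Reactants: 4 dimethyl 3-methyl-4-oxocyclohex-2-ene-1,1-dicarboxylate; 5 (4-bromobut-1-yn-1-yl)trimethylsilane; 6 allyl bromide
Product: 9 dimethyl (2S,3S)-3-methyl-4-oxo-3-(prop-2-en-1-yl)-2-[4-(trimethylsilyl)but-3-yn-1-yl]cyclohexane-1,1-dicarboxylate, via Grignard reagent 7 (not isolated), via magnesium enolate 8 (not isolated)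
Conditions: 5, Mg, Et2O, rt; CuBr·SMe2 (5 mol %), 1-[2-(dicyclohexylphosphino)ferrocenyl]ethyldiphenylphosphine (rev-Josiphos, 6 mol %, antipode selected for the 5S configuration), t-BuOMe, −78 °C, slow addition of 4; then 6 (3 equiv), DMPU, −78 to 0 °C
Reagents that add atoms: none
Why: Copper-catalysed asymmetric conjugate addition of a Grignard reagent to an α-methyl cyclic enone with a chiral ferrocenyl diphosphine, followed by C-allylation of the magnesium enolate, is a known one-flask way to a quaternary centre next to a tertiary one: the catalyst sets C5 (S) on addition, and allyl bromide then enters C10 on the face anti to the new C5 chain, so the butynyl and allyl arms come out trans (C10 S) and the methyl group cis to the butynyl arm.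

Step 5
Reactants: 9 dimethyl (2S,3S)-3-methyl-4-oxo-3-(prop-2-en-1-yl)-2-[4-(trimethylsilyl)but-3-yn-1-yl]cyclohexane-1,1-dicarboxylate
Product: 10 dimethyl (2S,3S)-2-(but-3-yn-1-yl)-3-methyl-4-oxo-3-(prop-2-en-1-yl)cyclohexane-1,1-dicarboxylate
Conditions: K2CO3 (0.5 equiv), MeOH, rt
Reagents that add atoms: none
Why: Base-catalysed methanolysis of the alkynyl C–Si bond is selective here because C10 is quaternary, the esters are already methyl esters and nothing else in 9 responds to K2CO3 in methanol at room temperature.

Step 6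
Reactants: 10 dimethyl (2S,3S)-2-(but-3-yn-1-yl)-3-methyl-4-oxo-3-(prop-2-en-1-yl)cyclohexane-1,1-dicarboxylate
Product: 11 dimethyl (2S,3S)-2-(but-3-yn-1-yl)-3-methyl-4-oxo-3-(2-oxoethyl)cyclohexane-1,1-dicarboxylate
Conditions: K2OsO4·2H2O (2 mol %), NaIO4 (4 equiv), 2,6-lutidine (2 equiv), 1,4-dioxane/H2O (3:1), rt
Reagents that add atoms: sodium periodate, [Na+].[O-]I(=O)(=O)=O
Why: Lemieux–Johnson oxidation (osmium-catalysed dihydroxylation, then periodate cleavage of the diol) cuts the terminal alkene to the aldehyde and leaves the alkyne, which is osmylated far more slowly, untouched, while 2,6-lutidine suppresses side reactions of the keto aldehyde.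

Step 7
Reactants: 11 dimethyl (2S,3S)-2-(but-3-yn-1-yl)-3-methyl-4-oxo-3-(2-oxoethyl)cyclohexane-1,1-dicarboxylate
Product: 14 dimethyl (4aR,5R,8aS)-5-formyl-4a-methyl-6-methylidene-4-oxooctahydronaphthalene-1,1(2H)-dicarboxylate, via enamine 12 (not isolated), via iminium ion 13 (not isolated)
Conditions: pyrrolidine (20 mol %), Cu(OTf)2 (10 mol %), PPh3 (40 mol %), ClCH2CH2Cl, 50 °C, Ar; aq. NaH2PO4/Na2HPO4 (pH 7) work-up
Reagents that add atoms: none
Why: Proposed new method: pyrrolidine condenses with the unhindered formyl group of 11 to give the E-enamine 12, whose nucleophilic carbon C9 attacks, anti to the metal, the terminal alkyne activated by the copper–PPh3 π-acid formed from Cu(OTf)2 (most likely monovalent copper after reduction by the phosphine), so that C9 bonds to the internal carbon C8; protodemetalation of the vinylcopper gives iminium ion 13 and hydrolysis releases 14 and the amine. The closest known reaction type is the amine/copper (or amine/gold) co-catalysed Conia-ene carbocyclisation of formyl and keto alkynes, established for 5-exo-dig closures; a 6-exo-dig closure at an enamine carbon next to a quaternary centre has not been shown. Ring B closes in the 6-exo-dig mode, and because the C5 and C10 arms are held trans-diequatorial on ring A only the trans-fused chair is within reach. C9, the only new stereocentre, is set in that chair with the enamine carbon C11 pseudo-equatorial, and should 13 lose and regain H9, axial protonation anti to the C10 methyl leads to the same equatorial formyl epimer. The step needs exo over endo attack (secured by the short tether C10–C5–C6–C7 between C9 and C8 and the preference of a terminal alkyne for attack at its internal carbon), aldehyde over ketone enamine formation (secured by the C1 ketone being flanked by quaternary C10) and an alkene that stays out of conjugation (favoured because the α-branched aldehyde 14 recondenses with pyrrolidine slowly and the work-up is buffered).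

Step 8
Reactants: 14 dimethyl (4aR,5R,8aS)-5-formyl-4a-methyl-6-methylidene-4-oxooctahydronaphthalene-1,1(2H)-dicarboxylate
Product: 15 dimethyl (4aR,5R,8aS)-5-(2-methoxyethenyl)-4a-methyl-6-methylidene-4-oxooctahydronaphthalene-1,1(2H)-dicarboxylate (expected as an E/Z mixture)
Conditions: Ph3P(CH2OMe)Cl (1.3 equiv), KN(SiMe3)2 (1.2 equiv), THF, 0 °C; ylide solution added to 14 at −78 °C, then to −20 °C
Reagents that add atoms: (methoxymethyl)triphenylphosphonium chloride, COC[P+](c1ccccc1)(c1ccccc1)c1ccccc1.[Cl-]
Why: Wittig olefination with the methoxymethylene ylide takes the aldehyde much faster than the C1 ketone, which is flanked by the quaternary C10, and adding the ylide at −78 °C lets carbonyl addition outrun deprotonation at C9, so the C9 configuration and the unconjugated C8=C17 alkene should be kept.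

Step 9
Reactants: 15 dimethyl (4aR,5R,8aS)-5-(2-methoxyethenyl)-4a-methyl-6-methylidene-4-oxooctahydronaphthalene-1,1(2H)-dicarboxylate
Product: 16 methyl (1R,4S,4aR,5R,8aS)-4-hydroxy-1-(hydroxymethyl)-5-(2-methoxyethenyl)-4a-methyl-6-methylidenedecahydronaphthalene-1-carboxylate
Conditions: LiAlH(OtBu)3 (6 equiv), THF, 0 °C, then 45 °C; aq. potassium sodium tartrate
Reagents that add atoms: none
Why: LiAlH(OtBu)3 reduces ketones in the cold and, on warming, one ester of a malonate-type gem-diester but no isolated ester: at C1 hydride is delivered axially, on the face opposite the axial C10 methyl, to give the equatorial alcohol (1S), and at C4 it takes the exposed equatorial ester and not the axial one that lies 1,3-diaxial to the C10 methyl, which makes C4 a stereocentre (R) and stops at the β-alkoxy ester.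

Step 10
Reactants: 16 methyl (1R,4S,4aR,5R,8aS)-4-hydroxy-1-(hydroxymethyl)-5-(2-methoxyethenyl)-4a-methyl-6-methylidenedecahydronaphthalene-1-carboxylate
Product: 17 methyl (1R,4S,4aR,5R,8aS)-4-hydroxy-1-{[(1H-imidazol-1-ylcarbonothioyl)oxy]methyl}-5-(2-methoxyethenyl)-4a-methyl-6-methylidenedecahydronaphthalene-1-carboxylate
Conditions: 1,1'-thiocarbonyldiimidazole (1.3 equiv), DMAP (10 mol %), CH2Cl2, rt
Reagents that add atoms: 1,1'-thiocarbonyldiimidazole, S=C(n1ccnc1)n1ccnc1
Why: O-Thioacylation with 1,1'-thiocarbonyldiimidazole takes the primary alcohol, while the equatorial C1 hydroxyl, crowded by the quaternary C10 and the C9 side chain, reacts much more slowly and stays free.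

Step 11
Reactants: 17 methyl (1R,4S,4aR,5R,8aS)-4-hydroxy-1-{[(1H-imidazol-1-ylcarbonothioyl)oxy]methyl}-5-(2-methoxyethenyl)-4a-methyl-6-methylidenedecahydronaphthalene-1-carboxylate
Product: 18 methyl (1R,4S,4aR,5R,8aS)-4-hydroxy-5-(2-methoxyethenyl)-1,4a-dimethyl-6-methylidenedecahydronaphthalene-1-carboxylate
Conditions: Bu3SnH (2.5 equiv), AIBN (0.2 equiv), xylene, 130 °C
Reagents that add atoms: none
Why: Barton–McCombie deoxygenation: the tin radical adds to the thiocarbonyl sulfur, the C–O bond fragments to the primary radical, and hydrogen transfer from Bu3SnH gives the C4 methyl group without touching the enol ether, the isolated alkene or any stereocentre.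

Step 12
Reactants: 18 methyl (1R,4S,4aR,5R,8aS)-4-hydroxy-5-(2-methoxyethenyl)-1,4a-dimethyl-6-methylidenedecahydronaphthalene-1-carboxylate
Product: 19 methyl (1R,4S,4aR,5R,8aS)-4-acetoxy-5-(2-methoxyethenyl)-1,4a-dimethyl-6-methylidenedecahydronaphthalene-1-carboxylate
Conditions: Ac2O (5 equiv), DMAP (0.5 equiv), pyridine, 40 °C
Reagents that add atoms: acetic anhydride, CC(=O)OC(C)=O
Why: DMAP-catalysed acetylation of the hindered equatorial alcohol proceeds with retention at C1 under basic conditions that the enol ether tolerates.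

Step 13
Reactants: 19 methyl (1R,4S,4aR,5R,8aS)-4-acetoxy-5-(2-methoxyethenyl)-1,4a-dimethyl-6-methylidenedecahydronaphthalene-1-carboxylate
Product: 20 methyl (1R,4S,4aS,5R,8aS)-4-acetoxy-1,4a-dimethyl-6-methylidene-5-(2-oxoethyl)decahydronaphthalene-1-carboxylate
Conditions: 2 M HCl/THF (1:10), 0 °C to rt
Reagents that add atoms: water, O
Why: Acid-catalysed hydrolysis of the methyl enol ether (C-protonation, hydration of the oxocarbenium ion, loss of methanol) unmasks the C12 aldehyde, and dilute acid in wet THF is mild enough for the acetate, the axial ester and the 1,1-disubstituted alkene.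

Step 14
Reactants: 20 methyl (1R,4S,4aS,5R,8aS)-4-acetoxy-1,4a-dimethyl-6-methylidene-5-(2-oxoethyl)decahydronaphthalene-1-carboxylate
Product: 21 methyl (1R,4S,4aS,5R,8aS)-4-acetoxy-1,4a-dimethyl-6-methylidene-5-[(2E)-3-methyl-4-oxobut-2-en-1-yl]decahydronaphthalene-1-carboxylate
Conditions: Ph3P=C(CH3)CHO (1.5 equiv), toluene, 90 °C
Reagents that add atoms: 2-(triphenylphosphoranylidene)propanal, CC(C=O)=P(c1ccccc1)(c1ccccc1)c1ccccc1
Why: Wittig olefination with the formyl-stabilised ylide is not basic enough to enolise 20 and gives the trisubstituted enal with E geometry, because the reversible addition of stabilised ylides leads to the less crowded alkene.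

Step 15
Reactants: 21 methyl (1R,4S,4aS,5R,8aS)-4-acetoxy-1,4a-dimethyl-6-methylidene-5-[(2E)-3-methyl-4-oxobut-2-en-1-yl]decahydronaphthalene-1-carboxylate
Product: 22 methyl (1R,4S,4aS,5R,8aS)-4-acetoxy-1,4a-dimethyl-6-methylidene-5-[(2E)-3-methylpenta-2,4-dien-1-yl]decahydronaphthalene-1-carboxylate (CNP0235031.1)
Conditions: Ph3PCH3Br (1.5 equiv), KOtBu (1.4 equiv), THF, 0 °C; then 21, −78 to 0 °C
Reagents that add atoms: methyltriphenylphosphonium bromide, C[P+](c1ccccc1)(c1ccccc1)c1ccccc1.[Br-]
Why: Wittig methylenation of the enal carbonyl turns it into the terminal vinyl group and completes the conjugated diene, the hindered C1 acetate and axial C4 ester being inert to the ylide at 0 °C and the 12E alkene being unaffected.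

**Compound list**

1 | dimethyl 4-oxocyclohexane-1,1-dicarboxylate | COC(=O)C1(C(=O)OC)CCC(=O)CC1 | starting material
2 | dimethyl 4-oxocyclohex-2-ene-1,1-dicarboxylate | COC(=O)C1(C(=O)OC)C=CC(=O)CC1 | intermediate
3 | dimethyl 3-iodo-4-oxocyclohex-2-ene-1,1-dicarboxylate | COC(=O)C1(C(=O)OC)C=C(I)C(=O)CC1 | intermediate
4 | dimethyl 3-methyl-4-oxocyclohex-2-ene-1,1-dicarboxylate | COC(=O)C1(C(=O)OC)C=C(C)C(=O)CC1 | intermediate
5 | (4-bromobut-1-yn-1-yl)trimethylsilane | C[Si](C)(C)C#CCCBr | starting material
6 | allyl bromide (3-bromoprop-1-ene) | C=CCBr | starting material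
7 | [4-(trimethylsilyl)but-3-yn-1-yl]magnesium bromide | C[Si](C)(C)C#CCC[Mg]Br | intermediate
8 | bromomagnesium (3S)-4,4-bis(methoxycarbonyl)-2-methyl-3-[4-(trimethylsilyl)but-3-yn-1-yl]cyclohex-1-en-1-olate | CC1=C(O[Mg]Br)CCC(C(=O)OC)(C(=O)OC)[C@H]1CCC#C[Si](C)(C)C | intermediate
9 | dimethyl (2S,3S)-3-methyl-4-oxo-3-(prop-2-en-1-yl)-2-[4-(trimethylsilyl)but-3-yn-1-yl]cyclohexane-1,1-dicarboxylate (butynyl and allyl trans) | C=CC[C@]1(C)C(=O)CCC(C(=O)OC)(C(=O)OC)[C@H]1CCC#C[Si](C)(C)C | intermediate
10 | dimethyl (2S,3S)-2-(but-3-yn-1-yl)-3-methyl-4-oxo-3-(prop-2-en-1-yl)cyclohexane-1,1-dicarboxylate | C=CC[C@]1(C)C(=O)CCC(C(=O)OC)(C(=O)OC)[C@H]1CCC#C | intermediate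
11 | dimethyl (2S,3S)-2-(but-3-yn-1-yl)-3-methyl-4-oxo-3-(2-oxoethyl)cyclohexane-1,1-dicarboxylate | O=CC[C@]1(C)C(=O)CCC(C(=O)OC)(C(=O)OC)[C@H]1CCC#C | intermediate
12 | dimethyl (2S,3R)-2-(but-3-yn-1-yl)-3-methyl-4-oxo-3-[(E)-2-(pyrrolidin-1-yl)ethenyl]cyclohexane-1,1-dicarboxylate (enamine of 11) | C1CCN(C1)/C=C/[C@]2(C)C(=O)CCC(C(=O)OC)(C(=O)OC)[C@H]2CCC#C | intermediate
13 | pyrrolidinium iminium ion of 14 (C11=N+, ring configuration as in 14) | C(=[N+]1CCCC1)[C@@H]2C(=C)CC[C@H]3[C@@]2(C)C(=O)CCC3(C(=O)OC)C(=O)OC | intermediate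
14 | dimethyl (4aR,5R,8aS)-5-formyl-4a-methyl-6-methylidene-4-oxooctahydronaphthalene-1,1(2H)-dicarboxylate (trans-decalin, formyl equatorial and cis to the angular methyl) | O=C[C@@H]1C(=C)CC[C@H]2[C@@]1(C)C(=O)CCC2(C(=O)OC)C(=O)OC | intermediate
15 | dimethyl (4aR,5R,8aS)-5-(2-methoxyethenyl)-4a-methyl-6-methylidene-4-oxooctahydronaphthalene-1,1(2H)-dicarboxylate (E/Z mixture) | COC=C[C@@H]1C(=C)CC[C@H]2[C@@]1(C)C(=O)CCC2(C(=O)OC)C(=O)OC | intermediate
16 | methyl (1R,4S,4aR,5R,8aS)-4-hydroxy-1-(hydroxymethyl)-5-(2-methoxyethenyl)-4a-methyl-6-methylidenedecahydronaphthalene-1-carboxylate (E/Z mixture; ester axial, CH2OH and C1–OH equatorial) | COC=C[C@@H]1C(=C)CC[C@H]2[C@@]1(C)[C@@H](O)CC[C@@]2(CO)C(=O)OC | intermediate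
17 | methyl (1R,4S,4aR,5R,8aS)-4-hydroxy-1-{[(1H-imidazol-1-ylcarbonothioyl)oxy]methyl}-5-(2-methoxyethenyl)-4a-methyl-6-methylidenedecahydronaphthalene-1-carboxylate (E/Z mixture) | COC=C[C@@H]1C(=C)CC[C@H]2[C@@]1(C)[C@@H](O)CC[C@@]2(COC(=S)n3ccnc3)C(=O)OC | intermediate
18 | methyl (1R,4S,4aR,5R,8aS)-4-hydroxy-5-(2-methoxyethenyl)-1,4a-dimethyl-6-methylidenedecahydronaphthalene-1-carboxylate (E/Z mixture) | COC=C[C@@H]1C(=C)CC[C@H]2[C@@]1(C)[C@@H](O)CC[C@@]2(C)C(=O)OC | intermediate
19 | methyl (1R,4S,4aR,5R,8aS)-4-acetoxy-5-(2-methoxyethenyl)-1,4a-dimethyl-6-methylidenedecahydronaphthalene-1-carboxylate (E/Z mixture) | COC=C[C@@H]1C(=C)CC[C@H]2[C@@]1(C)[C@@H](OC(C)=O)CC[C@@]2(C)C(=O)OC | intermediate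
20 | methyl (1R,4S,4aS,5R,8aS)-4-acetoxy-1,4a-dimethyl-6-methylidene-5-(2-oxoethyl)decahydronaphthalene-1-carboxylate | O=CC[C@@H]1C(=C)CC[C@H]2[C@@]1(C)[C@@H](OC(C)=O)CC[C@@]2(C)C(=O)OC | intermediate
21 | methyl (1R,4S,4aS,5R,8aS)-4-acetoxy-1,4a-dimethyl-6-methylidene-5-[(2E)-3-methyl-4-oxobut-2-en-1-yl]decahydronaphthalene-1-carboxylate | O=C/C(C)=C/C[C@@H]1C(=C)CC[C@H]2[C@@]1(C)[C@@H](OC(C)=O)CC[C@@]2(C)C(=O)OC | intermediate
22 | methyl (1R,4S,4aS,5R,8aS)-4-acetoxy-1,4a-dimethyl-6-methylidene-5-[(2E)-3-methylpenta-2,4-dien-1-yl]decahydronaphthalene-1-carboxylate (CNP0235031.1) | C=C/C(C)=C/C[C@@H]1C(=C)CC[C@H]2[C@@]1(C)[C@@H](OC(C)=O)CC[C@@]2(C)C(=O)OC | target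

**Step count and risks**

Total: 15 steps. Longest linear sequence: 15 steps, from 1 to 22; 5 and 6 enter in step 4.

The three steps most likely to fail are step 7, step 4 and step 9.

First, step 7. The closure may be slow at an enamine carbon next to a quaternary centre, the new C8=C17 alkene may migrate into conjugation with the aldehyde through the enamine of the product, and the C9 configuration may erode on long exposure to the amine. The fallback sets out from 11. TIPSOTf and Et3N (CH2Cl2, −78 to 0 °C) should convert the aldehyde, which enolises far more readily than the C1 ketone, into triisopropylsilyl enol ether F1. Ph3PAuCl/AgSbF6 (5 mol %) in CH2Cl2/H2O at room temperature should then bring about the known monovalent-gold-catalysed 6-exo-dig addition of a silyl enol ether to a terminal alkyne. This forms the same C8–C9 bond through the same chair, needs no amine (so the enamine pathway to the conjugated enal is closed) and, after loss of the silyl group, comes back to the route at 14.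

Second, step 4. Conjugate addition may stall at a β-carbon that lies between the α-methyl group and the quaternary C4, the enantioselectivity may be low on so hindered an enone, and the crowded enolate may allylate on oxygen. The fallback sets out from 4. Addition of 7 with CuBr·SMe2 alone (THF, −78 °C) and allylation as before should give the racemate: enolate 8 together with its enantiomer, (3R)-enolate F2, and then 9 together with its enantiomer, dimethyl (2R,3R)-3-methyl-4-oxo-3-(prop-2-en-1-yl)-2-[4-(trimethylsilyl)but-3-yn-1-yl]cyclohexane-1,1-dicarboxylate F3. The trans relationship is set by the substrate and does not need the ligand. Preparative chromatography on a chiral stationary phase (amylose tris(3,5-dimethylphenylcarbamate), supercritical CO2/MeOH) separates 9 from F3, and the route is rejoined at 9.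

Third, step 9. The hydride may discriminate poorly between the two ester groups, both esters may be reduced, or the facial selectivity at C1 may be poor with this bulky reagent. The fallback sets out from 15. NaBH4 (MeOH, 0 °C) reduces only the ketone, by the same axial approach, to hydroxy diester F4. LiOH (THF/MeOH/H2O, 40 °C) saponifies the exposed equatorial ester and leaves the axial one, which is shielded by the C10 methyl, to give hydroxy acid F5. i-BuOCOCl and N-methylmorpholine (THF, −15 °C) convert the acid into mixed carbonic anhydride F6, which NaBH4 (THF/H2O, 0 °C) reduces to the primary alcohol without touching the methyl ester, and the route is rejoined at 16.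

**Further compounds**

F1 | step 7 | dimethyl (2S,3R)-2-(but-3-yn-1-yl)-3-methyl-4-oxo-3-{2-[(triisopropylsilyl)oxy]ethenyl}cyclohexane-1,1-dicarboxylate (E/Z mixture) | CC(C)[Si](C(C)C)(C(C)C)OC=C[C@]1(C)C(=O)CCC(C(=O)OC)(C(=O)OC)[C@H]1CCC#C
F2 | step 4 | bromomagnesium (3R)-4,4-bis(methoxycarbonyl)-2-methyl-3-[4-(trimethylsilyl)but-3-yn-1-yl]cyclohex-1-en-1-olate | CC1=C(O[Mg]Br)CCC(C(=O)OC)(C(=O)OC)[C@@H]1CCC#C[Si](C)(C)C
F3 | step 4 | dimethyl (2R,3R)-3-methyl-4-oxo-3-(prop-2-en-1-yl)-2-[4-(trimethylsilyl)but-3-yn-1-yl]cyclohexane-1,1-dicarboxylate | C=CC[C@@]1(C)C(=O)CCC(C(=O)OC)(C(=O)OC)[C@@H]1CCC#C[Si](C)(C)C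
F4 | step 9 | dimethyl (4S,4aR,5R,8aS)-4-hydroxy-5-(2-methoxyethenyl)-4a-methyl-6-methylideneoctahydronaphthalene-1,1(2H)-dicarboxylate (E/Z mixture) | COC=C[C@@H]1C(=C)CC[C@H]2[C@@]1(C)[C@@H](O)CCC2(C(=O)OC)C(=O)OC
F5 | step 9 | (1R,4S,4aR,5R,8aS)-4-hydroxy-1-(methoxycarbonyl)-5-(2-methoxyethenyl)-4a-methyl-6-methylidenedecahydronaphthalene-1-carboxylic acid (E/Z mixture; acid equatorial, ester axial) | COC=C[C@@H]1C(=C)CC[C@H]2[C@@]1(C)[C@@H](O)CC[C@@]2(C(=O)O)C(=O)OC
F6 | step 9 | isobutyl mixed carbonic anhydride of F5 (E/Z mixture) | COC=C[C@@H]1C(=C)CC[C@H]2[C@@]1(C)[C@@H](O)CC[C@@]2(C(=O)OC(=O)OCC(C)C)C(=O)OC
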